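**Strategy.** The route rests on cutting the C4–C5 bond of the dihydropyran ring. The cross-ring dienol ether O2–C3=C4–C5=C6 with its allylic C11 acetate is read as an O-allenyl acetal (O2–C3=C4=C11) plus a cyclopentenyl C5 iodide plus acetate. One palladium-catalysed operation joins C5 to the central allene carbon, closes the pyran ring, creates the conjugated diene and delivers the C11 acetate through a π-allyl intermediate. The precursor is a fully oxygenated iodocyclopentene (C7, C8, C9 set from (S)-4-silyloxycyclopentenone) whose C1 is a mixed silyl allenyl acetal; the C1 ester and the two isovalerates follow.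

Key step: step 11

Remark: iridoid numbering is used for every compound (ring atoms C1 acetal carbon, O2, C3, C4, C5, C6, C7, C8, C9; C10 = CH2 on C8, C11 = CH2 on C4; β is the face of H-9); C1 of 17–22 is an epimer mixture that converges at lactol 22, and acid 24 is made in step 13 on the assumption that only its hydroxy acid precursor is reliably stocked.

**Step 1**
Reactants: 1 (S)-4-(tert-butyldimethylsilyloxy)cyclopent-2-en-1-one; 2 formaldehyde
Product: 4 (4R,5S)-4-(tert-butyldimethylsilyloxy)-5-(hydroxymethyl)cyclopent-2-en-1-one, via lithium dienolate 3 (not isolated)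
Conditions: LiN(iPr)2, THF, −78 °C; HCHO (gas, cracked from paraformaldehyde), −78 °C; aq NH4Cl
Reagents that add atoms: none
Why: Kinetic deprotonation at the α′ methylene (C8) and aldol addition to formaldehyde should place the hydroxymethyl group trans to the C7 silyloxy group, a centre that is re-enolised in step 3 so its configuration is of no consequence (aldol reaction).

**Step 2**
Reactants: 4 (4R,5S)-4-(tert-butyldimethylsilyloxy)-5-(hydroxymethyl)cyclopent-2-en-1-one
Product: 5 (4R,5S)-4-(tert-butyldimethylsilyloxy)-5-[(tert-butyldimethylsilyloxy)methyl]cyclopent-2-en-1-one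
Conditions: tBuMe2SiCl, imidazole, DMF, 0 °C → rt
Reagents that add atoms: tert-butyldimethylsilyl chloride, CC(C)(C)[Si](C)(C)Cl
Why: Silyl ether formation at the primary alcohol blocks retro-aldol loss of formaldehyde in the next enolisation and touches no stereocentre.

**Step 3**
Reactants: 5 (4R,5S)-4-(tert-butyldimethylsilyloxy)-5-[(tert-butyldimethylsilyloxy)methyl]cyclopent-2-en-1-one
Product: 8 (4R,5S)-4-(tert-butyldimethylsilyloxy)-5-[(tert-butyldimethylsilyloxy)methyl]-5-(triethylsilyloxy)cyclopent-2-en-1-one, via potassium dienolate 6 (not isolated), via potassium alkoxide 7 (not isolated)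
Conditions: KN(SiMe3)2, THF, −78 °C; 2-(phenylsulfonyl)-3-phenyloxaziridine, −78 °C; then Et3SiOTf, −78 → 0 °C
Reagents that add atoms: 2-(phenylsulfonyl)-3-phenyloxaziridine, O=S(=O)(c1ccccc1)N1OC1c1ccccc1; triethylsilyl trifluoromethanesulfonate, CC[Si](CC)(CC)OS(=O)(=O)C(F)(F)F
Why: The planar tetrasubstituted enolate should be hydroxylated by the N-sulfonyloxaziridine on the face anti to the neighbouring C7 silyloxy group, which sets C8 with its oxygen β and the CH2OTBS arm cis to the C7 oxygen, and the alkoxide is silylated in the same flask (enolate oxidation of the Davis type).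

**Step 4**
Reactants: 8 (4R,5S)-4-(tert-butyldimethylsilyloxy)-5-[(tert-butyldimethylsilyloxy)methyl]-5-(triethylsilyloxy)cyclopent-2-en-1-one
Product: 9 (4R,5S)-4-(tert-butyldimethylsilyloxy)-5-[(tert-butyldimethylsilyloxy)methyl]-2-iodo-5-(triethylsilyloxy)cyclopent-2-en-1-one
Conditions: I2, pyridine, CH2Cl2, 0 °C → rt
Reagents that add atoms: iodine, [I][I]
Why: Pyridine-mediated α-iodination of the enone (conjugate addition of pyridine, iodination of the enolate, elimination) installs the C5 iodide that later starts the ring closure and affects no stereocentre.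

**Step 5**
Reactants: 9 (4R,5S)-4-(tert-butyldimethylsilyloxy)-5-[(tert-butyldimethylsilyloxy)methyl]-2-iodo-5-(triethylsilyloxy)cyclopent-2-en-1-one
Product: 10 (3R,4S)-3-(tert-butyldimethylsilyloxy)-4-[(tert-butyldimethylsilyloxy)methyl]-1-iodo-5-methylidene-4-(triethylsilyloxy)cyclopent-1-ene
Conditions: Ph3PCH3Br, KN(SiMe3)2, THF, 0 °C → rt
Reagents that add atoms: methyltriphenylphosphonium bromide, C[P+](c1ccccc1)(c1ccccc1)c1ccccc1.[Br-]
Why: Wittig methylenation of the C9 ketone introduces C1; the ketone has no α-hydrogen, so the basic ylide can neither epimerise nor eliminate.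

**Step 6**
Reactants: 10 (3R,4S)-3-(tert-butyldimethylsilyloxy)-4-[(tert-butyldimethylsilyloxy)methyl]-1-iodo-5-methylidene-4-(triethylsilyloxy)cyclopent-1-ene
Product: 12 primary alcohol (C1 = CH2OH on C9; H-9 β; C5 iodide; 7α-OTBS; 8β-OTES; 8α-CH2OTBS), via B-alkyl-9-BBN adduct 11 (not isolated)
Conditions: 9-BBN, THF, 0 °C → rt; then NaOH, H2O2, 0 °C
Reagents that add atoms: hydrogen peroxide, OO
Why: Anti-Markovnikov hydroboration–oxidation of the 1,1-disubstituted alkene should occur from the β face, anti to the C8 CH2OTBS arm and the cis C7 silyloxy group that shield the α face, so that hydrogen is delivered to C9 on the β face and C1 ends α.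

**Step 7**
Reactants: 12 primary alcohol
Product: 14 carboxylic acid (C1 = CO2H; otherwise as 12), via aldehyde 13 (not isolated)
Conditions: TEMPO (0.2 equiv), PhI(OAc)2, MeCN–H2O, rt
Reagents that add atoms: water, O
Why: Oxoammonium oxidation in wet acetonitrile takes the alcohol through the aldehyde hydrate to the acid under near-neutral conditions that should spare the alkenyl iodide, the silyl ethers and the C9 centre.

**Step 8**
Reactants: 14 carboxylic acid; 15 propargyl bromide
Product: 16 prop-2-ynyl ester of 14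
Conditions: KHCO3, DMF, rt
Reagents that add atoms: none
Why: SN2 O-alkylation of the carboxylate needs no activation of the acyl group and only a weak base, so C9 should not epimerise.

**Step 9**
Reactants: 16 prop-2-ynyl ester of 14
Product: 18 mixed acetal (C1 bears H; OTBS; OCH2C≡CH; both C1 epimers), via diisobutylaluminium hemiacetal 17 (not isolated)
Conditions: iBu2AlH, CH2Cl2, −78 °C; then pyridine, tBuMe2SiOTf, −78 → −40 °C
Reagents that add atoms: tert-butyldimethylsilyl trifluoromethanesulfonate, CC(C)(C)[Si](C)(C)OS(=O)(=O)C(F)(F)F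
Why: Single hydride addition to the ester gives an aluminium hemiacetal that is stable at low temperature and is O-silylated in the flask (reductive silylation of an ester); C1 forms without control, which is harmless because both epimers converge at lactol 22.

**Step 10**
Reactants: 18 mixed silyl prop-2-ynyl acetal
Product: 19 mixed acetal (C1 bears H; OTBS; OCH=C=CH2; both C1 epimers)
Conditions: KOtBu (0.3 equiv), THF, 0 °C → rt
Reagents that add atoms: none
Why: Base-catalysed prototropic isomerisation of a propargyl ether to the allenyl ether is the standard alkoxyallene synthesis, and the silyl acetal, silyl ethers and alkenyl iodide tolerate catalytic tert-butoxide.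

**Step 11**
Reactants: 19 mixed silyl allenyl acetal
Product: 21 bicyclic dienol ether (1-OTBS, both epimers; 11-acetoxy; C3=C4 and C5=C6; 7α-OTBS; 8β-OTES; 10-OTBS; H-9 β), via allyl-PdI(PPh3) complex 20 (not isolated)
Conditions: Pd(PPh3)4 (10 mol %), Bu4NOAc, MeCN, 50 °C
Reagents that add atoms: tetrabutylammonium acetate, CC(=O)[O-].CCCC[N+](CCCC)(CCCC)CCCC
Why: Zerovalent palladium inserts into the C5–I bond and the alkenylpalladium iodide adds across the distal C4=C11 π bond of the tethered alkoxyallene, C5 bonding to the central carbon C4, to give the 1-alkoxy-η3-allyl complex 20 (C3–C4–C11), which acetate attacks at C11 with release of zerovalent palladium. The closest known reaction type is the cyclising Heck-type carbopalladation of allenes with anion capture of the π-allyl intermediate. The pyran ring (O2, C1, C9, C5, C4, C3) is closed in the 6-exo-trig mode with respect to the C4=C11 bond that is consumed, whereas closure onto the allene terminus C3 would give a five-membered ring and forgo the π-allyl stabilisation. No stereocentre is created: C9 is untouched, C1 is carried through as an epimer mixture and the C3=C4 geometry is fixed by the ring. The step needs the acetate to end at C11 and not at C3; attack at C3 would give an allylic acylal that the catalyst re-ionises, so the conjugated dienol ether O2–C3=C4–C5=C6 with the C11 acetate is the thermodynamic sink, and the π-allyl has no β-hydrogen that could be lost. The C7 oxygen is kept as a silyl ether so that it cannot ionise under palladium, and the silyl acetal at C1 does not ionise either.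

**Step 12**
Reactants: 21 bicyclic dienol ether
Product: 22 lactol (1-OH, anomer mixture; otherwise as 21)
Conditions: Bu4NF, AcOH, THF, −20 → 0 °C
Reagents that add atoms: none
Why: Buffered fluoride should cleave the anomeric silyl ether selectively, because a hemiacetal oxide leaves silicon far more readily than an alkyl alkoxide, and acetic acid protonates the lactolate at once (selective desilylation).

**Step 13**
Reactants: 23 3-hydroxy-3-methylbutanoic acid
Product: 24 3-acetoxy-3-methylbutanoic acid
Conditions: AcCl (neat), rt; then H2O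
Reagents that add atoms: acetyl chloride, CC(=O)Cl
Why: O-Acetylation of the tertiary alcohol with neat acetyl chloride, followed by aqueous work-up that returns any acyl chloride or mixed anhydride to the free acid.

**Step 14**
Reactants: 22 lactol; 24 3-acetoxy-3-methylbutanoic acid
Product: 25 1β-(3-acetoxy-3-methylbutanoyloxy) compound (11-acetoxy; 7α-OTBS; 8β-OTES; 10-OTBS)
Conditions: DIC, DMAP (0.1 equiv), CH2Cl2, −20 → 0 °C
Reagents that add atoms: none
Why: Steglich acylation of the anomerising lactol should give the 1β ester, with the acyloxy group trans to the C9–C8 bond as in other 1-O-acyl iridoids, which sets C1 as S while the anomers funnel through ring–chain tautomerism.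

**Step 15**
Reactants: 25 1β-ester tris-silyl ether
Product: 26 7α,8β,10-triol (1β ester and 11-acetate retained)
Conditions: HF·pyridine, pyridine, THF, 0 °C → rt
Reagents that add atoms: none
Why: Pyridine-buffered hydrogen fluoride removes the two TBS ethers and the TES ether by Si–O cleavage without the base that would cleave the anomeric ester or the acid strength that would ionise the allylic acetate.

**Step 16**
Reactants: 26 7α,8β,10-triol
Product: 27 target
Conditions: (Me2CHCH2CO)2O, DMAP (cat), pyridine, CH2Cl2, 0 °C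
Reagents that add atoms: 3-methylbutanoic anhydride, CC(C)CC(=O)OC(=O)CC(C)C
Why: DMAP-catalysed acylation esterifies the primary C10 and the secondary allylic C7 hydroxyl groups, while the tertiary C8 hydroxyl is too hindered to react.

**Compound list**

1 | (S)-4-(tert-butyldimethylsilyloxy)cyclopent-2-en-1-one | O=C1C=C[C@@H](O[Si](C)(C)C(C)(C)C)C1 | starting material
2 | formaldehyde (monomer from paraformaldehyde) | C=O | starting material
3 | lithium dienolate of 1 | [Li]OC1=C[C@H](O[Si](C)(C)C(C)(C)C)C=C1 | intermediate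
4 | (4R,5S)-4-(tert-butyldimethylsilyloxy)-5-(hydroxymethyl)cyclopent-2-en-1-one (CH2OH trans to OTBS) | O=C1C=C[C@@H](O[Si](C)(C)C(C)(C)C)[C@@H]1CO | intermediate
5 | (4R,5S)-4-(tert-butyldimethylsilyloxy)-5-[(tert-butyldimethylsilyloxy)methyl]cyclopent-2-en-1-one | O=C1C=C[C@@H](O[Si](C)(C)C(C)(C)C)[C@@H]1CO[Si](C)(C)C(C)(C)C | intermediate
6 | potassium dienolate of 5 | [K]OC1=C(CO[Si](C)(C)C(C)(C)C)[C@H](O[Si](C)(C)C(C)(C)C)C=C1 | intermediate
7 | potassium alkoxide of the 8β-hydroxy ketone | O=C1C=C[C@@H](O[Si](C)(C)C(C)(C)C)[C@@]1(O[K])CO[Si](C)(C)C(C)(C)C | intermediate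
8 | (4R,5S)-4-(tert-butyldimethylsilyloxy)-5-[(tert-butyldimethylsilyloxy)methyl]-5-(triethylsilyloxy)cyclopent-2-en-1-one (7α-OTBS; 8β-OTES; 8α-CH2OTBS) | O=C1C=C[C@@H](O[Si](C)(C)C(C)(C)C)[C@@]1(O[Si](CC)(CC)CC)CO[Si](C)(C)C(C)(C)C | intermediate
9 | (4R,5S)-2-iodo derivative of 8 (iodide on C5) | O=C1C([I])=C[C@@H](O[Si](C)(C)C(C)(C)C)[C@@]1(O[Si](CC)(CC)CC)CO[Si](C)(C)C(C)(C)C | intermediate
10 | (3R,4S)-3-(tert-butyldimethylsilyloxy)-4-[(tert-butyldimethylsilyloxy)methyl]-1-iodo-5-methylidene-4-(triethylsilyloxy)cyclopent-1-ene | C=C1C([I])=C[C@@H](O[Si](C)(C)C(C)(C)C)[C@@]1(O[Si](CC)(CC)CC)CO[Si](C)(C)C(C)(C)C | intermediate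
11 | B-alkyl-9-borabicyclo[3.3.1]nonane adduct (boron on C1; H-9 β) | C1CC2CCCC(C1)B2C[C@H]1C([I])=C[C@@H](O[Si](C)(C)C(C)(C)C)[C@@]1(O[Si](CC)(CC)CC)CO[Si](C)(C)C(C)(C)C | intermediate
12 | primary alcohol (C1 = CH2OH on C9, α; H-9 β; C5 iodide; 7α-OTBS; 8β-OTES; 8α-CH2OTBS) | OC[C@H]1C([I])=C[C@@H](O[Si](C)(C)C(C)(C)C)[C@@]1(O[Si](CC)(CC)CC)CO[Si](C)(C)C(C)(C)C | intermediate
13 | aldehyde (C1 = CHO; otherwise as 12) | O=C[C@H]1C([I])=C[C@@H](O[Si](C)(C)C(C)(C)C)[C@@]1(O[Si](CC)(CC)CC)CO[Si](C)(C)C(C)(C)C | intermediate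
14 | carboxylic acid (C1 = CO2H; otherwise as 12) | OC(=O)[C@H]1C([I])=C[C@@H](O[Si](C)(C)C(C)(C)C)[C@@]1(O[Si](CC)(CC)CC)CO[Si](C)(C)C(C)(C)C | intermediate
15 | propargyl bromide (3-bromoprop-1-yne) | C#CCBr | starting material
16 | prop-2-ynyl ester of 14 | C#CCOC(=O)[C@H]1C([I])=C[C@@H](O[Si](C)(C)C(C)(C)C)[C@@]1(O[Si](CC)(CC)CC)CO[Si](C)(C)C(C)(C)C | intermediate
17 | diisobutylaluminium hemiacetal of 16 (C1 epimers) | C#CCOC(O[Al](CC(C)C)CC(C)C)[C@H]1C([I])=C[C@@H](O[Si](C)(C)C(C)(C)C)[C@@]1(O[Si](CC)(CC)CC)CO[Si](C)(C)C(C)(C)C | intermediate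
18 | mixed tert-butyldimethylsilyl prop-2-ynyl acetal at C1 (C1 epimers) | C#CCOC(O[Si](C)(C)C(C)(C)C)[C@H]1C([I])=C[C@@H](O[Si](C)(C)C(C)(C)C)[C@@]1(O[Si](CC)(CC)CC)CO[Si](C)(C)C(C)(C)C | intermediate
19 | mixed tert-butyldimethylsilyl propa-1,2-dienyl acetal at C1 (C1 epimers) | C=C=COC(O[Si](C)(C)C(C)(C)C)[C@H]1C([I])=C[C@@H](O[Si](C)(C)C(C)(C)C)[C@@]1(O[Si](CC)(CC)CC)CO[Si](C)(C)C(C)(C)C | intermediate
20 | (η3-allyl)PdI(PPh3) complex of the cyclised skeleton (allyl = C3–C4–C11; drawn as the C11 σ-form) | I[Pd](P(c1ccccc1)(c1ccccc1)c1ccccc1)CC1=COC(O[Si](C)(C)C(C)(C)C)[C@H]2C1=C[C@@H](O[Si](C)(C)C(C)(C)C)[C@@]2(O[Si](CC)(CC)CC)CO[Si](C)(C)C(C)(C)C | intermediate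
21 | bicyclic dienol ether (1-OTBS, C1 epimers; 11-acetoxy; 7α-OTBS; 8β-OTES; 10-OTBS; H-9 β) | CC(=O)OCC1=COC(O[Si](C)(C)C(C)(C)C)[C@H]2C1=C[C@@H](O[Si](C)(C)C(C)(C)C)[C@@]2(O[Si](CC)(CC)CC)CO[Si](C)(C)C(C)(C)C | intermediate
22 | lactol (1-OH, anomer mixture; otherwise as 21) | CC(=O)OCC1=COC(O)[C@H]2C1=C[C@@H](O[Si](C)(C)C(C)(C)C)[C@@]2(O[Si](CC)(CC)CC)CO[Si](C)(C)C(C)(C)C | intermediate
23 | 3-hydroxy-3-methylbutanoic acid | CC(C)(O)CC(=O)O | starting material
24 | 3-acetoxy-3-methylbutanoic acid | CC(=O)OC(C)(C)CC(=O)O | intermediate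
25 | 1β-(3-acetoxy-3-methylbutanoyloxy) tris-silyl ether (11-acetoxy; 7α-OTBS; 8β-OTES; 10-OTBS) | CC(=O)OCC1=CO[C@@H](OC(=O)CC(C)(C)OC(C)=O)[C@H]2C1=C[C@@H](O[Si](C)(C)C(C)(C)C)[C@@]2(O[Si](CC)(CC)CC)CO[Si](C)(C)C(C)(C)C | intermediate
26 | 7α,8β,10-triol (1β ester; 11-acetate) | CC(=O)OCC1=CO[C@@H](OC(=O)CC(C)(C)OC(C)=O)[C@H]2C1=C[C@@H](O)[C@@]2(O)CO | intermediate
27 | target, (1S,7R,8S,9S) in iridoid numbering: 1β-(3-acetoxy-3-methylbutanoyloxy), 11-acetoxy, 7α- and 10-isovaleryloxy, 8β-hydroxy | CC(=O)OCC1=CO[C@@H](OC(=O)CC(C)(C)OC(C)=O)[C@H]2C1=C[C@@H](OC(=O)CC(C)C)[C@@]2(O)COC(=O)CC(C)C | target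

**Step count.** Total: 16 steps. Longest linear sequence: 15 steps (steps 1–12 and 14–16); step 13 is a one-step side branch.

**Steps most likely to fail**

1. Step 11 (key step). The alkenylpalladium species may add to the allenyl ether of a second molecule and oligomerise faster than it cyclises, may close onto the allene terminus to give the five-membered ring, or may lose iodide reductively. The fallback sets out from alcohol 12 and comes back at lactol 22. Alcohol 12 is oxidised with DMP to aldehyde 13. This is coupled intermolecularly with methoxyallene and Bu4NOAc under Pd(PPh3)4 to give the methyl dienol ether aldehyde F1. PPTS in wet THF should then hydrolyse the enol ether, and the resulting 1,5-dialdehyde equivalent closes to 22 by lactolisation. The pyran ring is then closed through the O2–C1 bond instead of the C4–C5 bond.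

2. Step 14. Under the basic acylation conditions the lactol may open to the aldehyde and dienol, which then expels the C11 acetate by β-elimination, or acylation may occur from the α face. The fallback sets out from 19 and comes back at 26. The cascade of step 11 is run with tBuMe2SiOH and Cs2CO3 in place of the acetate salt, so that the π-allyl intermediate is captured as the C11 silyl ether F2, which is no leaving group. Buffered Bu4NF gives the lactol F3. Steglich acylation with 24 gives the 1β ester F4. HF·pyridine gives the tetraol F5. Selective acetylation of the unhindered primary allylic C11 hydroxyl (AcCl, 2,4,6-collidine, −78 °C) then gives 26.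

3. Step 6. 9-BBN may approach the exocyclic alkene from the α face if the C8 triethylsilyloxy group shields the β face more than the CH2OTBS arm shields the α face; hydrogen would then be delivered to C9 on the wrong face. The fallback sets out from 10 and comes back at 14, and replaces kinetic face selection by thermodynamic control. The same hydroboration then gives the C9-epimeric alcohol F6, and DMP oxidation gives the epimeric aldehyde F7, whose formyl group is cis to the effectively larger C8 silyloxy group. Brief equilibration through the dienol (DBU, CH2Cl2, 0 °C) should give the trans aldehyde 13. NaClO2, NaH2PO4 and 2-methyl-2-butene then oxidise 13 to acid 14.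

**Further compounds**

F1 | step 11 | methyl dienol ether aldehyde (C5 bears C(CH2OAc)=CH–OMe; C1 = CHO; otherwise as 13) | O=C[C@H]1C(C(COC(C)=O)=COC)=C[C@@H](O[Si](C)(C)C(C)(C)C)[C@@]1(O[Si](CC)(CC)CC)CO[Si](C)(C)C(C)(C)C
F2 | step 14 | bicyclic dienol ether with 11-OTBS in place of 11-acetoxy (1-OTBS, C1 epimers) | CC(C)(C)[Si](C)(C)OCC1=COC(O[Si](C)(C)C(C)(C)C)[C@H]2C1=C[C@@H](O[Si](C)(C)C(C)(C)C)[C@@]2(O[Si](CC)(CC)CC)CO[Si](C)(C)C(C)(C)C
F3 | step 14 | lactol with 11-OTBS (1-OH, anomer mixture) | CC(C)(C)[Si](C)(C)OCC1=COC(O)[C@H]2C1=C[C@@H](O[Si](C)(C)C(C)(C)C)[C@@]2(O[Si](CC)(CC)CC)CO[Si](C)(C)C(C)(C)C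
F4 | step 14 | 1β-(3-acetoxy-3-methylbutanoyloxy) compound with 11-OTBS | CC(C)(C)[Si](C)(C)OCC1=CO[C@@H](OC(=O)CC(C)(C)OC(C)=O)[C@H]2C1=C[C@@H](O[Si](C)(C)C(C)(C)C)[C@@]2(O[Si](CC)(CC)CC)CO[Si](C)(C)C(C)(C)C
F5 | step 14 | 7α,8β,10,11-tetraol with the 1β ester | OCC1=CO[C@@H](OC(=O)CC(C)(C)OC(C)=O)[C@H]2C1=C[C@@H](O)[C@@]2(O)CO
F6 | step 6 | C9 epimer of alcohol 12 (H-9 α) | OC[C@@H]1C([I])=C[C@@H](O[Si](C)(C)C(C)(C)C)[C@@]1(O[Si](CC)(CC)CC)CO[Si](C)(C)C(C)(C)C
F7 | step 6 | C9 epimer of aldehyde 13 (H-9 α) | O=C[C@@H]1C([I])=C[C@@H](O[Si](C)(C)C(C)(C)C)[C@@]1(O[Si](CC)(CC)CC)CO[Si](C)(C)C(C)(C)C
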